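**Plan**

- Retrosynthesis: the carbocycle (C3a–C4–C5–C6–C7–C7a, benzofuranone numbering) is cut at C4=C5 (aldol condensation) and C6–C7 (enol-ether acylation); then C7a=C7 (lactone methylenation), C3a–allyl, C3a–C4 (formyl) and C2–C3 (crotylboration).
- Enabling feature: the six-membered ring is a vinylogous ester. C7a is the enol-ether carbon of the oxolane, C6 the ketone, C5 (OMe) its only enolisable α-carbon, and C4 an aldehyde-level carbon on the quaternary, non-enolisable C3a. This C5-nucleophile/C4-electrophile pair is set up for 6-(enolendo)-exo-trig closure.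
- Forward: aryl aldehyde + (Z)-crotylboronate → syn homoallylic alcohol → cis-γ-butyrolactone (oxolane ring) → α-formyl lactone → α-allyl quaternary lactone → acetal → 2-methylene oxolane → C7 acylation → closure of the cyclohexadienone as the last ring.
- Stereochemistry: C2 and C3 come from one catalytic asymmetric (Z)-crotylboration (chair transition state, syn). C3a is set by substrate control, the allyl group entering anti to the cis C3-Me/C2-aryl face. No later step touches these centres.

Key step: step 9

Remark: benzofuranone numbering (O1, C2, C3, C3a, C4–C7, C7a) is used for the corresponding atoms of all intermediates.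
Assumption: (R)-TRIP directs crotyl transfer to the Re face of the aryl aldehyde, as in the parent allylboration; if the sense were opposite, (S)-TRIP would be used.

**Route**

Step 1
Reactants: 1 3,4,5-trimethoxybenzaldehyde; 2 (Z)-crotylboronic acid pinacol ester
Product: 4 (1R,2S)-2-methyl-1-(3,4,5-trimethoxyphenyl)but-3-en-1-ol, via pinacol borate ester 3 (not isolated)
Conditions: (R)-TRIP (5 mol %), 4 Å MS, toluene, −30 °C; aq. NaHCO3 work-up
Reagents that add atoms: (Z)-crotylboronic acid pinacol ester 2, C/C=C\CB1OC(C)(C)C(C)(C)O1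
Why: Chiral-phosphoric-acid-catalysed asymmetric crotylboration; the closed chair transition state translates the Z geometry of 2 into the syn relationship and the catalyst selects the aldehyde face, so C2 and C3 are both set here.

Step 2
Reactants: 4
Product: 6 (1R,2S)-2-methyl-1-(3,4,5-trimethoxyphenyl)butane-1,4-diol, via bis(9-BBN) adduct 5 (not isolated)
Conditions: 9-BBN (2.3 equiv), THF, 0 °C → rt; then NaOH, H2O2, 0 °C → rt
Reagents that add atoms: hydrogen peroxide, OO
Why: Anti-Markovnikov hydroboration–oxidation of the terminal alkene (the excess borane accommodates the free OH); no stereocentre is touched.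

Step 3
Reactants: 6
Product: 8 (4S,5R)-4-methyl-5-(3,4,5-trimethoxyphenyl)oxolan-2-one, via lactol 7 (not isolated)
Conditions: TEMPO (20 mol %), PhI(OAc)2 (2.5 equiv), CH2Cl2, rt
Reagents that add atoms: none
Why: TEMPO/PhI(OAc)2 oxidative lactonisation: the primary alcohol should be oxidised selectively, trapped by the benzylic OH as lactol 7 and oxidised on, carrying the syn pair into a cis-4,5-disubstituted lactone.

Step 4
Reactants: 8; 9 ethyl formate
Product: 11 (3E,4S,5R)-3-(hydroxymethylidene)-4-methyl-5-(3,4,5-trimethoxyphenyl)oxolan-2-one (in equilibrium with its 3-formyl tautomer), via sodium enolate 10 (not isolated)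
Conditions: NaH (2 equiv), HCO2Et (5 equiv), cat. EtOH, THF, 0 °C → rt; 1 M HCl work-up
Reagents that add atoms: ethyl formate 9, CCOC=O
Why: Crossed Claisen condensation (α-formylation) of the lactone enolate, driven by formation of the stabilised enolate 10; C3a is the only acidic position and C2/C3 cannot epimerise.

Step 5
Reactants: 11; 12 allyl methyl carbonate
Product: 13 (3S,4S,5R)-4-methyl-2-oxo-3-(prop-2-en-1-yl)-5-(3,4,5-trimethoxyphenyl)oxolane-3-carbaldehyde
Conditions: Pd(PPh3)4 (5 mol %), THF, rt
Reagents that add atoms: allyl methyl carbonate 12, C=CCOC(=O)OC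
Why: Tsuji–Trost allylation of a soft β-dicarbonyl enolate; the planar C3a should attack the π-allyl palladium complex from the face anti to the cis C3-methyl and C2-aryl groups, setting the quaternary centre with allyl trans to both, while any O-allylation is reversible under Pd(0).

Step 6
Reactants: 13
Product: 14 (3S,4S,5R)-3-(dimethoxymethyl)-4-methyl-3-(prop-2-en-1-yl)-5-(3,4,5-trimethoxyphenyl)oxolan-2-one
Conditions: MeOTMS (3 equiv), TMSOTf (5 mol %), CH2Cl2, −78 → −20 °C; pyridine quench
Reagents that add atoms: methoxytrimethylsilane, CO[Si](C)(C)C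
Why: Aprotic silyl-triflate-catalysed acetalisation masks the neopentyl aldehyde without exposing the α-formyl lactone to alcoholysis (retro-Claisen deformylation); the acetal is the latent C4 electrophile for step 9.

Step 7
Reactants: 14; 15 dimethyltitanocene
Product: 16 (2R,3S,4R)-4-(dimethoxymethyl)-3-methyl-5-methylidene-4-(prop-2-en-1-yl)-2-(3,4,5-trimethoxyphenyl)oxolane
Conditions: Cp2TiMe2 (2.5 equiv), toluene, 65 °C, dark; filtration through basic alumina
Reagents that add atoms: dimethyltitanocene 15, C[Ti](C)(C1C=CC=C1)C1C=CC=C1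
Why: Petasis methylenation of the lactone carbonyl introduces C7; acetal and alkenes are inert to the titanium methylidene, and because C3a is quaternary the exocyclic enol ether cannot migrate into the ring.

Step 8
Reactants: 16; 17 methoxyacetyl chloride
Product: 18 1-[(3R,4S,5R)-3-(dimethoxymethyl)-4-methyl-3-(prop-2-en-1-yl)-5-(3,4,5-trimethoxyphenyl)oxolan-2-ylidene]-3-methoxypropan-2-one (E/Z mixture, Z expected to predominate)
Conditions: pyridine (3 equiv), CH2Cl2, 0 °C → rt
Reagents that add atoms: methoxyacetyl chloride 17, COCC(=O)Cl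
Why: C-Acylation of an electron-rich 1,1-disubstituted enol ether by an inductively activated acyl chloride (attack at C7, then loss of the C7 proton from the oxocarbenium ion) should give the vinylogous ester carrying C5, C6 and the C5 methoxy group.

Step 9
Reactants: 18
Product: 21 (2R,3S,3aS)-5-methoxy-3-methyl-3a-(prop-2-en-1-yl)-2-(3,4,5-trimethoxyphenyl)-3,3a-dihydro-1-benzofuran-6(2H)-one, via silyl dienol ether 19 (not isolated), via dimethoxy ketone 20 (not isolated)
Conditions: Et3N (3 equiv), TMSOTf (1.5 equiv), CH2Cl2, −78 → 0 °C; then DBU, 0 °C → rt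
Reagents that add atoms: none
Why: Soft enolisation (TMSOTf/Et3N) converts the vinylogous ester into the 2-silyloxy diene 19 (a Danishefsky-type diene) by deprotonation at C5, the only enolisable carbon because C3a is quaternary; TMSOTf then ionises the dimethyl acetal to the C4 methoxycarbenium ion, which the C5 terminus of the diene captures. The closest known reaction type is the one-pot silyl enol ether formation/Mukaiyama aldol addition to an acetal, followed by base-induced β-elimination of methanol (Mukaiyama aldol condensation). The carbocycle closes by C4–C5 bond formation in a 6-(enolendo)-exo-trig mode, and E1cB loss of methanol from 20 with DBU installs C4=C5 and thus the cross-conjugated 5-methoxy dienone. No stereocentre of the target is created here: C4 and C5 of 20 are transient and erased, while C3a (step 5) and C2/C3 (step 1) are untouched. The step needs the exocyclic C7a=C7 bond in the E geometry (C6 syn to C3a); the O-silylated vinylogous ester is an oxocarbenium ion with a rotatable C7–C7a bond, so Z and E should interconvert before enol silane formation and only the E rotamer can reach C4 (Curtin–Hammett funnel). Capture of the C4 cation by the electron-rich aryl ring (strained bridged ring) or by the allyl group should be outpaced by the far more nucleophilic silyl dienol ether through a strain-free six-membered transition state, and the low temperature and amine buffer should keep the benzylic C2–O1 bond from ionising.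

**Compound list**

1 | 3,4,5-trimethoxybenzaldehyde | O=Cc1cc(OC)c(OC)c(OC)c1 | starting material
2 | (Z)-crotylboronic acid pinacol ester | C/C=C\CB1OC(C)(C)C(C)(C)O1 | starting material
3 | pinacol borate ester of 4 | CC1(C)OB(O[C@@H](c2cc(OC)c(OC)c(OC)c2)[C@H](C=C)C)OC1(C)C | intermediate (not isolated)
4 | (1R,2S)-2-methyl-1-(3,4,5-trimethoxyphenyl)but-3-en-1-ol | O[C@@H](c1cc(OC)c(OC)c(OC)c1)[C@H](C=C)C | intermediate
5 | O,C-bis(9-borabicyclo[3.3.1]nonan-9-yl) adduct of 4 | O(B1C2CCCC1CCC2)[C@@H](c1cc(OC)c(OC)c(OC)c1)[C@H](CCB1C2CCCC1CCC2)C | intermediate (not isolated)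
6 | (1R,2S)-2-methyl-1-(3,4,5-trimethoxyphenyl)butane-1,4-diol | O[C@@H](c1cc(OC)c(OC)c(OC)c1)[C@H](CCO)C | intermediate
7 | (4S,5R)-4-methyl-5-(3,4,5-trimethoxyphenyl)oxolan-2-ol (anomeric mixture) | C1C(O)O[C@@H](c2cc(OC)c(OC)c(OC)c2)[C@H]1C | intermediate (not isolated)
8 | (4S,5R)-4-methyl-5-(3,4,5-trimethoxyphenyl)oxolan-2-one | C1C(=O)O[C@@H](c2cc(OC)c(OC)c(OC)c2)[C@H]1C | intermediate
9 | ethyl formate | CCOC=O | starting material
10 | sodium enolate of 11 | [Na+].[O-]/C=C1/C(=O)O[C@@H](c2cc(OC)c(OC)c(OC)c2)[C@H]1C | intermediate (not isolated)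
11 | (3E,4S,5R)-3-(hydroxymethylidene)-4-methyl-5-(3,4,5-trimethoxyphenyl)oxolan-2-one | O/C=C1/C(=O)O[C@@H](c2cc(OC)c(OC)c(OC)c2)[C@H]1C | intermediate
12 | allyl methyl carbonate | C=CCOC(=O)OC | starting material
13 | (3S,4S,5R)-4-methyl-2-oxo-3-(prop-2-en-1-yl)-5-(3,4,5-trimethoxyphenyl)oxolane-3-carbaldehyde | C=CC[C@]1(C=O)C(=O)O[C@@H](c2cc(OC)c(OC)c(OC)c2)[C@H]1C | intermediate
14 | (3S,4S,5R)-3-(dimethoxymethyl)-4-methyl-3-(prop-2-en-1-yl)-5-(3,4,5-trimethoxyphenyl)oxolan-2-one | C=CC[C@]1(C(OC)OC)C(=O)O[C@@H](c2cc(OC)c(OC)c(OC)c2)[C@H]1C | intermediate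
15 | dimethyltitanocene (Cp2TiMe2) | C[Ti](C)(C1C=CC=C1)C1C=CC=C1 | starting material
16 | (2R,3S,4R)-4-(dimethoxymethyl)-3-methyl-5-methylidene-4-(prop-2-en-1-yl)-2-(3,4,5-trimethoxyphenyl)oxolane | C=CC[C@]1(C(OC)OC)C(=C)O[C@@H](c2cc(OC)c(OC)c(OC)c2)[C@H]1C | intermediate
17 | methoxyacetyl chloride | COCC(=O)Cl | starting material
18 | 1-[(3R,4S,5R)-3-(dimethoxymethyl)-4-methyl-3-(prop-2-en-1-yl)-5-(3,4,5-trimethoxyphenyl)oxolan-2-ylidene]-3-methoxypropan-2-one (Z isomer drawn) | C=CC[C@]1(C(OC)OC)/C(=C/C(=O)COC)O[C@@H](c2cc(OC)c(OC)c(OC)c2)[C@H]1C | intermediate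
19 | (E)-configured 2-(trimethylsilyloxy) dienol ether of 18 (C5=C6 geometry not defined) | C=CC[C@]1(C(OC)OC)/C(=C\C(O[Si](C)(C)C)=COC)O[C@@H](c2cc(OC)c(OC)c(OC)c2)[C@H]1C | intermediate (not isolated)
20 | (2R,3S,3aS)-4,5-dimethoxy-3-methyl-3a-(prop-2-en-1-yl)-2-(3,4,5-trimethoxyphenyl)-3,3a,4,5-tetrahydro-1-benzofuran-6(2H)-one (mixture at C4/C5) | C=CC[C@]12C(OC)C(OC)C(=O)C=C1O[C@@H](c1cc(OC)c(OC)c(OC)c1)[C@H]2C | intermediate (not isolated)
21 | (2R,3S,3aS)-5-methoxy-3-methyl-3a-(prop-2-en-1-yl)-2-(3,4,5-trimethoxyphenyl)-3,3a-dihydro-1-benzofuran-6(2H)-one | C=CC[C@]12C=C(OC)C(=O)C=C1O[C@@H](c1cc(OC)c(OC)c(OC)c1)[C@H]2C | target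

Total step count: 9. Longest linear sequence: 9 steps (from 1).

**Steps most likely to fail**

1. Step 9. The Z/E equilibration of the exocyclic C7a=C7 bond may be too slow before enol silane formation, so that the unreactive Z dienol ether accumulates. The C4 cation may also be captured by the aryl ring, or the Lewis acid may ionise the benzylic C2–O1 bond and epimerise C2. Fallback: it sets out from 18. The acetal is hydrolysed under mild protic conditions (PPTS, wet acetone, 40 °C) to (3R,4S,5R)-2-(3-methoxy-2-oxopropylidene)-4-methyl-3-(prop-2-en-1-yl)-5-(3,4,5-trimethoxyphenyl)oxolane-3-carbaldehyde F1. The ring is then closed by a base-mediated intramolecular aldol condensation (K2CO3, MeOH, 0 °C → rt), in which reversible addition of methoxide at C7a should equilibrate the alkene geometry. This avoids cationic intermediates and comes back to the route at 21.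

2. Step 8 (and, before it, step 7). C-Acylation of the hindered enol ether may be sluggish, giving way to ketene formation or hydrolysis of the enol ether, and methylenation of the α-quaternary lactone may be incomplete. Fallback: it sets out from 14 and bypasses 16. Methyllithium (THF, −78 °C) is added to the lactone to give the methyl hemiketal (3S,4S,5R)-3-(dimethoxymethyl)-2,4-dimethyl-3-(prop-2-en-1-yl)-5-(3,4,5-trimethoxyphenyl)oxolan-2-ol F2. Its alkoxide/methyl-ketone enolate dianion (LDA, 2.2 equiv; only the methyl group can enolise) undergoes crossed Claisen acylation with N-methoxy-N-methyl-2-methoxyacetamide to give the β-diketone, held as the hemiketal 1-[(3S,4S,5R)-3-(dimethoxymethyl)-2-hydroxy-4-methyl-3-(prop-2-en-1-yl)-5-(3,4,5-trimethoxyphenyl)oxolan-2-yl]-3-methoxypropan-2-one F3. Mild acid-catalysed cyclodehydration (PPTS, benzene, molecular sieves) re-forms the oxolane as the vinylogous ester and comes back to the route at 18.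

3. Step 5. Facial selectivity at C3a may be poor, or methoxide generated from the carbonate may cause retro-Claisen deformylation. Fallback: it sets out from 11. Mitsunobu O-allylation of the acidic enol (allyl alcohol, PPh3, DIAD, THF, 0 °C) gives (3E,4S,5R)-4-methyl-3-[(prop-2-en-1-yloxy)methylidene]-5-(3,4,5-trimethoxyphenyl)oxolan-2-one F4. Thermal Claisen rearrangement (toluene, 110 °C) then delivers the allyl group suprafacially to the C3a face anti to the C3-methyl/C2-aryl groups under neutral conditions and comes back to the route at 13.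

**Further compounds**

F1 | step 9 | (3R,4S,5R)-2-(3-methoxy-2-oxopropylidene)-4-methyl-3-(prop-2-en-1-yl)-5-(3,4,5-trimethoxyphenyl)oxolane-3-carbaldehyde (Z isomer drawn) | C=CC[C@]1(C=O)/C(=C/C(=O)COC)O[C@@H](c2cc(OC)c(OC)c(OC)c2)[C@H]1C
F2 | step 8 | (3S,4S,5R)-3-(dimethoxymethyl)-2,4-dimethyl-3-(prop-2-en-1-yl)-5-(3,4,5-trimethoxyphenyl)oxolan-2-ol (anomeric mixture) | C=CC[C@]1(C(OC)OC)C(C)(O)O[C@@H](c2cc(OC)c(OC)c(OC)c2)[C@H]1C
F3 | step 8 | 1-[(3S,4S,5R)-3-(dimethoxymethyl)-2-hydroxy-4-methyl-3-(prop-2-en-1-yl)-5-(3,4,5-trimethoxyphenyl)oxolan-2-yl]-3-methoxypropan-2-one | C=CC[C@]1(C(OC)OC)C(O)(CC(=O)COC)O[C@@H](c2cc(OC)c(OC)c(OC)c2)[C@H]1C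
F4 | step 5 | (3E,4S,5R)-4-methyl-3-[(prop-2-en-1-yloxy)methylidene]-5-(3,4,5-trimethoxyphenyl)oxolan-2-one | C=CCO/C=C1/C(=O)O[C@@H](c2cc(OC)c(OC)c(OC)c2)[C@H]1C
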